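Ring B carries four contiguous methoxylated carbons, C2'–C5'; they are taken from the four ring carbons of dimethyl squarate (1), while C1' and C6' come from the two alkyne carbons of 3,3-diethoxyprop-1-yne (2), whose acetal carbon later becomes C2 of ring C. The precursor is the 4-alkynyl-4-hydroxy-2,3-dimethoxycyclobutenone formed from 1 and 2. Heating it opens the four-membered ring to an alkynyl ketene that closes ring B as a 2,3-dimethoxybenzoquinone, forming the C1'–C2' bond and fixing the substitution pattern in one operation. Reductive methylation and acetal hydrolysis give the ring B aldehyde, which is joined to 2'-hydroxy-4',5',6'-trimethoxyacetophenone (3) by Claisen–Schmidt condensation and iodine-catalysed closure of ring C.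

Key step: step 2

Remark on the chemistry: acetophenone 3 is taken as a catalogue compound, and transient stereocenters are carried as racemates because the target is achiral.

Step 1
Reactants: 1 dimethyl squarate; 2 3,3-diethoxyprop-1-yne
Product: 5 rac-4-(3,3-diethoxyprop-1-yn-1-yl)-4-hydroxy-2,3-dimethoxycyclobut-2-en-1-one, via lithium acetylide 4 (not isolated)
Conditions: 2, n-BuLi, THF, −78 °C; then 1, THF, −78 °C; NH4Cl (aq) quench at −78 °C
Reagents that add atoms: none
Why: Alkynylation by 1,2-addition of a lithium acetylide to a ketone carbonyl: at −78 °C the acetylide should add once to one of the two equivalent carbonyls of the squarate ester (the alkoxide formed shuts down a second addition), and the carbinol stereocenter C4 arises as a racemate without control, which is harmless because step 2 destroys it.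

Step 2
Reactants: 5 rac-4-(3,3-diethoxyprop-1-yn-1-yl)-4-hydroxy-2,3-dimethoxycyclobut-2-en-1-one
Product: 8 5-(diethoxymethyl)-2,3-dimethoxy-1,4-benzoquinone, via enynyl ketene 6 (not isolated), via aryl diradical 7 (not isolated)
Conditions: p-xylene (degassed, 0.02 M), reflux (138 °C), Ar
Reagents that add atoms: none
Why: Heat should trigger a conrotatory 4π electrocyclic opening of the C1–C4 bond of 5 in which the donor hydroxyl rotates outward, so that the alkynyl group sits cis to the ketene in (Z)-ketene 6. The ketene carbon then bonds to the distal, acetal-bearing alkyne carbon (the C1'–C2' bond), closing ring B in a six-membered endo-dig mode to the aromatic diradical 7, and shift of the hydroxyl hydrogen to the neighbouring aryl σ-radical carbon (future C6') gives quinone 8. The closest known reaction type is the Moore rearrangement of squarate-derived 4-alkynyl-4-hydroxycyclobutenones to 2,3-dialkoxy-1,4-benzoquinones, the ketene counterpart of the Myers–Saito cyclisation. No stereocenter is created, and the carbinol stereocenter of 5 is erased. The step needs six-membered closure to win over five-membered exo-dig closure to a 2-alkylidenecyclopentene-1,3-dione, and the sp3 acetal carbon on the alkyne terminus secures this because it cannot stabilise the exocyclic vinyl radical of the five-membered path as an aryl, silyl or acyl group would. The substitution pattern needs no further control, since the acetal-bearing carbon can only become the ring carbon bonded to the former ketene carbon, and the hydroxyl is left unprotected so that it supplies the hydrogen at C6'.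

Step 3
Reactants: 8 5-(diethoxymethyl)-2,3-dimethoxy-1,4-benzoquinone
Product: 11 2,3,4,5-tetramethoxybenzaldehyde, via hydroquinone acetal 9 (not isolated), via tetramethoxyphenyl acetal 10 (not isolated)
Conditions: Na2S2O4, Bu4NBr (cat.), THF/H2O, Ar, rt; then KOH (aq), Me2SO4, rt; then 2 M HCl to pH 1, rt
Reagents that add atoms: dimethyl sulfate, COS(=O)(=O)OC; water, O
Why: Dithionite reduction of a benzoquinone followed by in situ Williamson O-methylation under phase-transfer conditions is a standard one-pot reductive methylation, and the closing aqueous-acid acetal hydrolysis makes acetal that opened early and acetal that survived converge on the same aldehyde.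

Step 4
Reactants: 11 2,3,4,5-tetramethoxybenzaldehyde; 3 2'-hydroxy-4',5',6'-trimethoxyacetophenone
Product: 13 (E)-1-(6-hydroxy-2,3,4-trimethoxyphenyl)-3-(2,3,4,5-tetramethoxyphenyl)prop-2-en-1-one, via aldol adduct 12 (not isolated)
Conditions: KOH, EtOH/H2O, rt; then dil. HCl
Reagents that add atoms: none
Why: Claisen–Schmidt (crossed aldol) condensation of a methyl ketone enolate with a non-enolisable aryl aldehyde, in which E1cB dehydration of the aldol should give the thermodynamically favoured E-enone while the phenoxide stays a spectator.

Step 5
Reactants: 13 (E)-1-(6-hydroxy-2,3,4-trimethoxyphenyl)-3-(2,3,4,5-tetramethoxyphenyl)prop-2-en-1-one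
Product: 15 Agehoustin B [5,6,7-trimethoxy-2-(2,3,4,5-tetramethoxyphenyl)-4H-chromen-4-one], via flavanone 14 (not isolated)
Conditions: I2 (10 mol%), DMSO, 130 °C
Reagents that add atoms: none
Why: Iodine-catalysed oxidative cyclisation of a 2'-hydroxychalcone: intramolecular oxa-Michael addition closes ring C to the flavanone, iodine dehydrogenates C2–C3 while DMSO reoxidises the HI formed, and the single flavanone stereocenter is erased on forming the 4-pyranone (any flavanone carried over from step 4 converges here).

Compound list
1 | dimethyl squarate (3,4-dimethoxycyclobut-3-ene-1,2-dione) | COC1=C(OC)C(=O)C1=O | starting material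
2 | 3,3-diethoxyprop-1-yne | C#CC(OCC)OCC | starting material
3 | 2'-hydroxy-4',5',6'-trimethoxyacetophenone [1-(6-hydroxy-2,3,4-trimethoxyphenyl)ethan-1-one] | CC(=O)c1c(O)cc(OC)c(OC)c1OC | starting material
4 | (3,3-diethoxyprop-1-yn-1-yl)lithium | [Li]C#CC(OCC)OCC | intermediate
5 | rac-4-(3,3-diethoxyprop-1-yn-1-yl)-4-hydroxy-2,3-dimethoxycyclobut-2-en-1-one | CCOC(OCC)C#CC1(O)C(OC)=C(OC)C1=O | intermediate
6 | (3Z)-7,7-diethoxy-4-hydroxy-2,3-dimethoxyhepta-1,3-dien-5-yn-1-one (enynyl ketene, alkyne cis to the ketene) | O=C=C(OC)/C(OC)=C(/O)C#CC(OCC)OCC | intermediate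
7 | 2-(diethoxymethyl)-6-hydroxy-4,5-dimethoxy-3-oxylphenyl diradical (aryl σ-radical between C–OH and C–CH(OEt)2, oxygen radical on the former ketene carbon) | CCOC(OCC)c1[c]c(O)c(OC)c(OC)c1[O] | intermediate
8 | 5-(diethoxymethyl)-2,3-dimethoxy-1,4-benzoquinone [5-(diethoxymethyl)-2,3-dimethoxycyclohexa-2,5-diene-1,4-dione] | CCOC(OCC)C1=CC(=O)C(OC)=C(OC)C1=O | intermediate
9 | 5-(diethoxymethyl)-2,3-dimethoxybenzene-1,4-diol | CCOC(OCC)c1cc(O)c(OC)c(OC)c1O | intermediate
10 | 1-(diethoxymethyl)-2,3,4,5-tetramethoxybenzene | CCOC(OCC)c1cc(OC)c(OC)c(OC)c1OC | intermediate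
11 | 2,3,4,5-tetramethoxybenzaldehyde | O=Cc1cc(OC)c(OC)c(OC)c1OC | intermediate
12 | rac-3-hydroxy-1-(6-hydroxy-2,3,4-trimethoxyphenyl)-3-(2,3,4,5-tetramethoxyphenyl)propan-1-one | COc1cc(C(O)CC(=O)c2c(O)cc(OC)c(OC)c2OC)c(OC)c(OC)c1OC | intermediate
13 | (E)-1-(6-hydroxy-2,3,4-trimethoxyphenyl)-3-(2,3,4,5-tetramethoxyphenyl)prop-2-en-1-one | COc1cc(/C=C/C(=O)c2c(O)cc(OC)c(OC)c2OC)c(OC)c(OC)c1OC | intermediate
14 | rac-5,6,7-trimethoxy-2-(2,3,4,5-tetramethoxyphenyl)chroman-4-one | COc1cc(C2CC(=O)c3c(OC)c(OC)c(OC)cc3O2)c(OC)c(OC)c1OC | intermediate
15 | Agehoustin B, 5,6,7-trimethoxy-2-(2,3,4,5-tetramethoxyphenyl)-4H-chromen-4-one | COc1cc(-c2cc(=O)c3c(OC)c(OC)c(OC)cc3o2)c(OC)c(OC)c1OC | target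

Total step count: 5. Longest linear sequence: 5 steps (1 and 2 to 15; acetophenone 3 enters at step 4).

Steps most likely to fail

Step 2. The ketene may close through the proximal alkyne carbon to a five-membered ring. The aryl σ-radical of 7 may abstract hydrogen from an ethoxy CH2 of the acetal instead of receiving the hydroxyl hydrogen. The acetal quinone may also degrade on prolonged heating. The fallback replaces the diradical pathway by the closed-shell alkenyl version of the same squarate benzannulation. It sets out from dimethyl squarate 1. (3,3-Diethoxyprop-1-en-2-yl)lithium F1, made from commercial 2-bromo-3,3-diethoxyprop-1-ene and t-BuLi in THF at −78 °C, would be added to 1 to give rac-4-(3,3-diethoxyprop-1-en-2-yl)-4-hydroxy-2,3-dimethoxycyclobut-2-en-1-one F2. Heating F2 in toluene at 110 °C should open it to the dienyl ketene (3Z)-5-(diethoxymethyl)-4-hydroxy-2,3-dimethoxyhexa-1,3,5-trien-1-one F3. Its 6π electrocyclisation and enolisation should deliver hydroquinone 9 directly, without radical intermediates. The route is rejoined at 9, and the methylation and hydrolysis of step 3 follow, with Na2S2O4 kept only to hold the reduced oxidation level.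

Step 3. The hydroquinone may re-oxidise in air before both phenols are capped. Methylation of the phenol flanked by the acetal may be incomplete. Early acetal loss may leave a chelated hydroxy aldehyde that alkylates slowly. The fallback traps the reduced ring as an isolable ester instead of alkylating it in situ. It sets out from quinone 8. Reductive acetylation (Zn, Ac2O, NaOAc, rt) should give 5-(diethoxymethyl)-2,3-dimethoxy-1,4-phenylene diacetate F4, which can be purified and stored. One-pot saponification and methylation under Ar (KOH, Me2SO4, Bu4NBr, THF/H2O) then releases each phenoxide only in the presence of the alkylating agent and should lead to acetal 10. The route is rejoined at 10 for the acid hydrolysis to aldehyde 11.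

Step 5. The electron-rich rings may be iodinated (C8 of ring A, C6' of ring B). HI may cleave the C5 methyl ether peri to the carbonyl. The reaction may also stall at the flavanone. The fallback separates ring closure from oxidation and uses a halogen-free oxidant. It sets out from chalcone 13. NaOAc in refluxing EtOH should give flavanone 14 as an isolated compound, and DDQ in refluxing 1,4-dioxane should then dehydrogenate C2–C3 to give target 15. No compound outside the list is made (F0).

Further compounds
F1 | step 2 | (3,3-diethoxyprop-1-en-2-yl)lithium | [Li]C(=C)C(OCC)OCC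
F2 | step 2 | rac-4-(3,3-diethoxyprop-1-en-2-yl)-4-hydroxy-2,3-dimethoxycyclobut-2-en-1-one | CCOC(OCC)C(=C)C1(O)C(OC)=C(OC)C1=O
F3 | step 2 | (3Z)-5-(diethoxymethyl)-4-hydroxy-2,3-dimethoxyhexa-1,3,5-trien-1-one | O=C=C(OC)/C(OC)=C(/O)C(=C)C(OCC)OCC
F4 | step 3 | 5-(diethoxymethyl)-2,3-dimethoxy-1,4-phenylene diacetate | CCOC(OCC)c1cc(OC(C)=O)c(OC)c(OC)c1OC(C)=O
F0 | step 5 | none | none
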